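**Assumption:** the target has no stereocentre and no stereogenic double bond, so it is a single achiral compound and no stereocontrol is needed.

## Retrosynthetic overview

1. Protection: catechol aldehyde 1 is O-benzylated to aldehyde 2, so the electrophile carries no free phenol.
2. Ester C–O bond: Meldrum's acid 3 is opened by hexadecan-1-ol 4 to give malonate half-ester 5, which already carries the C16 ester.
3. Key C–C bond (Cα–Cβ of the side chain): Knoevenagel–Doebner condensation (aldol-type) of 2 with 5, through arylidenemalonate 6, gives cinnamate 7 with loss of CO2.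
4. Final operation: hydrogenation of 7 saturates the alkene (8) and removes both benzyl groups to give target 9.
5. No ring is formed: the only ring, the benzene ring, is bought intact in 1.

## Route

**Step 1**
Reactants: 1 3,4-dihydroxybenzaldehyde
Product: 2 3,4-bis(benzyloxy)benzaldehyde
Conditions: BnBr (2.3 equiv), K2CO3 (3 equiv), DMF, N2, 60 °C
Reagents that add atoms: benzyl bromide, BrCc1ccccc1
Why: Williamson ether synthesis, in which K2CO3 deprotonates both phenols and each phenoxide displaces bromide from the benzylic halide by SN2, while the aldehyde has no α-hydrogen and is untouched; no stereocentre.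

**Step 2**
Reactants: 3 2,2-dimethyl-1,3-dioxane-4,6-dione (Meldrum's acid); 4 hexadecan-1-ol
Product: 5 3-(hexadecyloxy)-3-oxopropanoic acid (hexadecyl hydrogen malonate)
Conditions: toluene, reflux (110 °C), 4–5 h; recrystallise from hexane
Reagents that add atoms: none
Why: Ring-opening alcoholysis (acyl substitution) of the strongly electrophilic cyclic acylal by the primary alcohol with loss of acetone; the resulting half-acid is much less electrophilic, so it stops cleanly at the mono-ester.

**Step 3**
Reactants: 2 3,4-bis(benzyloxy)benzaldehyde; 5 3-(hexadecyloxy)-3-oxopropanoic acid (1.3 equiv)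
Product: 7 hexadecyl (E)-3-[3,4-bis(benzyloxy)phenyl]prop-2-enoate, via arylidenemalonic half-ester 6 (not isolated)
Conditions: pyridine, piperidine (0.1 equiv), 80 °C, 8 h; 1 M HCl work-up
Reagents that add atoms: none
Why: Knoevenagel condensation in its Doebner modification, an aldol-type condensation in which the malonate half-ester enolate adds to the piperidine-activated aldehyde, followed by dehydration and pyridine-promoted decarboxylation of the free carboxyl to give the thermodynamically favoured E-cinnamate; no stereocentre is formed.

**Step 4**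
Reactants: 7 hexadecyl (E)-3-[3,4-bis(benzyloxy)phenyl]prop-2-enoate
Product: 9 hexadecyl 3-(3,4-dihydroxyphenyl)propanoate, via saturated dibenzyl ether ester 8 (not isolated)
Conditions: H2 (1 atm), 10% Pd/C, EtOAc–EtOH 1:1, rt, 12 h; filter through Celite under N2
Reagents that add atoms: none
Why: Heterogeneous catalytic hydrogenation saturates the conjugated alkene first and then cleaves both aryl benzyl ethers by hydrogenolysis on the same catalyst, while the non-benzylic alkyl ester and the arene are inert at 1 atm and rt; the target has no stereocentre.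

## Compound list

1 | 3,4-dihydroxybenzaldehyde | O=Cc1ccc(O)c(O)c1 | starting material
2 | 3,4-bis(benzyloxy)benzaldehyde | O=Cc1ccc(OCc2ccccc2)c(OCc2ccccc2)c1 | intermediate
3 | 2,2-dimethyl-1,3-dioxane-4,6-dione (Meldrum's acid) | CC1(C)OC(=O)CC(=O)O1 | starting material
4 | hexadecan-1-ol | CCCCCCCCCCCCCCCCO | starting material
5 | 3-(hexadecyloxy)-3-oxopropanoic acid (hexadecyl hydrogen malonate) | CCCCCCCCCCCCCCCCOC(=O)CC(=O)O | intermediate
6 | 2-[3,4-bis(benzyloxy)benzylidene]propanedioic acid monohexadecyl ester (E/Z mixture, geometry lost on decarboxylation) | CCCCCCCCCCCCCCCCOC(=O)C(=Cc1ccc(OCc2ccccc2)c(OCc2ccccc2)c1)C(=O)O | intermediate (not isolated)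
7 | hexadecyl (E)-3-[3,4-bis(benzyloxy)phenyl]prop-2-enoate | CCCCCCCCCCCCCCCCOC(=O)/C=C/c1ccc(OCc2ccccc2)c(OCc2ccccc2)c1 | intermediate
8 | hexadecyl 3-[3,4-bis(benzyloxy)phenyl]propanoate | CCCCCCCCCCCCCCCCOC(=O)CCc1ccc(OCc2ccccc2)c(OCc2ccccc2)c1 | intermediate (not isolated)
9 | hexadecyl 3-(3,4-dihydroxyphenyl)propanoate | CCCCCCCCCCCCCCCCOC(=O)CCc1ccc(O)c(O)c1 | target

## Step count and risks

Total steps: 4. Longest linear sequence: 3 steps (1 → 2 → 7 → 9, or 3/4 → 5 → 7 → 9).

**Most likely to fail, first: step 3.** The waxy half-ester 5 can decarboxylate to hexadecyl acetate before it condenses with the electron-rich aldehyde, and that by-product is hard to separate from 7. The fallback sets out from 2 and returns at 7. Aldehyde 2 is condensed with malonic acid itself (pyridine, cat. piperidine, 90 °C), passing through 2-[3,4-bis(benzyloxy)benzylidene]propanedioic acid F1 (not isolated). This decarboxylates to crystalline (E)-3-[3,4-bis(benzyloxy)phenyl]prop-2-enoic acid F2, isolated by acidification. F2 is then esterified with hexadecan-1-ol 4 under Steglich conditions (DCC, cat. DMAP, CH2Cl2, 0 °C to rt) to give 7.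

**Second: step 4.** Hydrogenolysis of the two benzyl ethers on a poorly soluble, waxy substrate may stall at mono-benzyl ethers. The fallback sets out from 1 (with 5) and returns at 9, avoiding benzyl groups altogether. Unprotected 1 is condensed directly with 5 (pyridine, cat. piperidine, 60 °C, N2) through 2-(3,4-dihydroxybenzylidene)propanedioic acid monohexadecyl ester F3 (not isolated) to hexadecyl (E)-3-(3,4-dihydroxyphenyl)prop-2-enoate F4 (hexadecyl caffeate). The only reduction left is the easy alkene saturation (H2 1 atm, 10% Pd/C, EtOAc, rt, 1–2 h), which gives 9.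

**Third: step 2.** Thermal alcoholysis may give some diester or decarboxylated material, and the soap-like half-acid 5 is awkward to purify. The fallback sets out from 4 and returns at 5. Alcohol 4 is coupled with commercial 3-(tert-butoxy)-3-oxopropanoic acid (DCC, cat. DMAP, CH2Cl2, 0 °C to rt) to give tert-butyl hexadecyl propanedioate F5, a neutral diester that is easy to chromatograph. TFA–CH2Cl2 (1:4, rt) then removes the tert-butyl group and delivers 5.

## Further compounds

F1 | step 3 | 2-[3,4-bis(benzyloxy)benzylidene]propanedioic acid | O=C(O)C(=Cc1ccc(OCc2ccccc2)c(OCc2ccccc2)c1)C(=O)O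
F2 | step 3 | (E)-3-[3,4-bis(benzyloxy)phenyl]prop-2-enoic acid | O=C(O)/C=C/c1ccc(OCc2ccccc2)c(OCc2ccccc2)c1
F3 | step 4 | 2-(3,4-dihydroxybenzylidene)propanedioic acid monohexadecyl ester (E/Z mixture) | CCCCCCCCCCCCCCCCOC(=O)C(=Cc1ccc(O)c(O)c1)C(=O)O
F4 | step 4 | hexadecyl (E)-3-(3,4-dihydroxyphenyl)prop-2-enoate | CCCCCCCCCCCCCCCCOC(=O)/C=C/c1ccc(O)c(O)c1
F5 | step 2 | tert-butyl hexadecyl propanedioate | CCCCCCCCCCCCCCCCOC(=O)CC(=O)OC(C)(C)C
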